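## The problem

Target 28 is two fully substituted 1,4-benzoquinone rings joined through their C6 carbons by an unbranched chain of thirteen methylene groups. Ring A (C1 carbonyl, C2 methoxy, C3 methyl, C4 carbonyl, C5 hydroxyl, C6 tether) and ring B (B1 carbonyl, B2 hydroxyl, B3 methyl, B4 carbonyl, B5 hydroxyl, B6 tether) differ only in the methyl group on the C2 oxygen. There is no stereocentre and no ring fusion, so nothing has to be controlled in space; the difficulty lies in regiochemistry and oxidation level. A 2,5-dihydroxyquinone exchanges its carbonyl and hydroxyl oxygens by tautomerism, so a late methylation could tell neither ring A from ring B nor the C2 oxygen from the C5 oxygen; the single O-methyl group must be placed while ring A is still an arene. Hydroxyquinones are vinylogous acids that are easily reduced and attacked by nucleophiles, and the quinone methoxy group is a vinylogous ester that hydrolyses or exchanges. Both quinones therefore have to be raised from phenols in the last steps, after the functionless tether is complete. The enabling feature is that C2 (oxygen), C3 (methyl), C4 (oxygen) and C6 (alkyl) of ring A form the pattern of a 2-methyl-5-alkylresorcinol, and that C5 is the carbon at which a folded polyketide carries its carboxyl group. Ring A is thus the cyclised form of a 4-methyl-3,5,7-triketo ester whose C7 ketone bears the tether; closing that chain between its C2 and C7 (ring A bond C5–C6) gives a resorcylate whose ester at C5 distinguishes the oxygens at C2 and C4.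

## Retrosynthesis

Chain atoms of triketo ester 17 map onto ring A as follows: chain C2 becomes C5, C3 becomes C4, C4 becomes C3, C5 becomes C2, C6 becomes C1 and C7 becomes C6.

**Ring oxygens (28 back to 23).** The first cut removes the four C–O bonds outside the resorcinol pattern: C1–O and C5–O of ring A, B1–O and B5–O of ring B. It leads through hexahydroxy arene 27, heptaacetate 26 and bis-quinone 24 to triphenol 23. Carrying all four oxygens of each ring as ethers from the start would require telling the C2 methoxy from many other ether oxygens at the end; in 23 it is the only ether left, and both rings pass through the same reagents together. The forward steps must oxidise each ring at the free carbon para to a phenol (C1, B1; Teuber oxidation), add an oxygen nucleophile at the last ring CH (C5, B5; Thiele–Winter acetoxylation), and unveil and air-oxidise 27 without touching the methoxy group.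

**Differentiating groups (23 back to 19).** Next the benzyl ethers of ring B are restored (22), a carboxyl group is put back on C5 (acid 21, ester 20), and the O-methyl bond at C2 is cut to give resorcylate 19. The ester is what makes the cut at the methyl ether clean: it chelates the C4 hydroxyl, so only the C2 oxygen is alkylated. The neighbouring option, statistical mono-methylation of a symmetric resorcinol, is avoided. The ester is then expendable, because the ortho hydroxyl and para methoxy make C5 easy to protonate and decarboxylate. The forward sequence asks for one selective methylation, one hydrolysis with decarboxylation and one hydrogenolysis.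

**Ring A (19 back to 17).** The key cut opens ring A bond C5–C6, the bond between chain C2 and chain C7 of 17. Against the neighbouring ring bonds this cut has the advantage that the nucleophile is a β-keto ester carbon and the electrophile a ketone, and that the arene methyl and both oxygens are already in the chain. The precursor is acyclic and made of carbonyl units only. The forward reaction must favour this aldol over Claisen closure onto the ester and over aldol from the tether methylene.

**Chain C6–C7 (17 back to 15 and 12).** Cutting between chain C6 and C7 gives the seven-carbon diketo ester 15 as its 2,4,6-trianion and the tether as Weinreb amide 12. This cut separates the polyketide head from the lipid tail at the only carbonyl of the tail, and it delivers the ester directly instead of a sensitive triketo acid. The forward acylation must occur at the terminal carbon of the trianion and stop at the ketone stage.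

**Diketo ester (15 back to 13).** Cutting the bond between C4 and C5 of 15 leads to the commercial β-keto ester 13 and an acetyl donor; the methyl branch is already in 13. The forward step is a γ-acylation of a β-keto ester dianion.

**Tether (12 back to 4 and 9).** The saturated chain of 12 comes from alkene 11, cut at the benzylic double bond into phosphonium salt 4 and aldehyde 9. A Wittig reaction joins a one-carbon benzylic unit to a thirteen-carbon unit; the alkene geometry is irrelevant, but its hydrogenation must spare the benzyl ethers.

**Building blocks (4 back to 1; 9 back to 5).** Salt 4 follows from alcohol 3, ester 2 and commercial acid 1, which already has the ring B substitution. Aldehyde 9 follows from ozonolysis of amide 7, made from commercial erucic acid 5, whose double bond lies exactly thirteen carbons from the carboxyl group.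

## Roads not taken

**Alternative 1:** The tether is cut on both sides of its central carbon. A4 (1,3-dithiane) would be lithiated and alkylated with ring A bromide A2, then lithiated again and alkylated with ring B bromide A3 to give A1. Desulfurisation, hydrogenolysis and the same two-stage oxidation of both rings would follow.
- Merits: this is the most convergent of the plans, the two halves come from closely related chemistry, and no step is mechanistically delicate. In convergency and in predictability of the carbon–carbon bond formations it is better than the chosen plan.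
- Weak points: A2 needs one methyl and one benzyl ether on a symmetric resorcinol, which means a statistical mono-alkylation, the very problem of the target. The central carbon has no function in 28, so the linchpin and its removal are overhead. Two six-carbon chains must be built separately, and the second alkylation of a 2-alkyl dithiane anion with an unactivated primary bromide is slow.
- Comparison: the chosen plan sets against this a non-statistical placement of the O-methyl group, a tether taken whole from one fatty acid, and a shorter sequence.

**Alternative 2:** Ring A is cut at C1–C2, with the ring made from a squarate-derived cyclobutenone. Heating A6 would open the four-membered ring to a dienylketene that closes onto the methoxy-bearing alkene carbon and gives hydroquinone A5. Oxidation and removal of the tert-butyl group would finish ring A.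
- Merits: ring A arrives with all four oxygens in place and with the C2 and C5 oxygens already different. For ring A this avoids both the para oxidation and the acetoxylation of a donor-substituted quinone, and in that respect it is better than the chosen plan.
- Weak points: A6 requires a β-methoxy alkenyllithium, which is prone to β-elimination, and its regioselective addition to an unsymmetrical cyclobutenedione. The C13 tether must be attached as an organolithium. Ring B still needs its own two-stage oxidation, now in the presence of a finished or masked ring A, so there are two endgames.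
- Comparison: the chosen plan runs one oxidation sequence on both rings at once and makes all carbon–carbon bonds by enolate and ylide chemistry.

**Alternative 3:** Ring B is cut at B2–B3 and B4–B5. Heating cyclobutenone A8 with siloxyalkyne A9 would insert the alkyne carbons as B3 and B4 and give resorcinol monosilyl ether A7.
- Merits: the benzannulation is regiospecific, runs under neutral thermal conditions and is convergent. As an arene construction it is at least as reliable as an aldol aromatisation.
- Weak points: it spends the key step on the ring whose substitution can be bought (as 1), and the oxygen differentiation it provides is wasted on the symmetric ring B. Ring A in A8 still needs a methyl and a benzyl ether set statistically. A8 and A9 each take several steps.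
- Comparison: the chosen plan builds the ring that needs differentiation and obtains that differentiation from the ring-forming step itself.

Key step: step 10

Assumption: the β-dicarbonyl compounds 15 and 17 and the hydroxyquinones are drawn as single tautomers although they exist as tautomeric mixtures, and 11 is used as an E/Z mixture because step 7 removes the double bond.

## Route

Step 1
Reactants: 1 3,5-dihydroxy-4-methylbenzoic acid
Product: 2 benzyl 3,5-bis(benzyloxy)-4-methylbenzoate
Conditions: BnBr (3.5 equiv), K2CO3, DMF, 60 °C
Reagents that add atoms: benzyl bromide, BrCc1ccccc1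
Why: Williamson alkylation of both phenoxides and the carboxylate; the benzyl ester is harmless because step 2 reduces it.

Step 2
Reactants: 2 benzyl 3,5-bis(benzyloxy)-4-methylbenzoate
Product: 3 [3,5-bis(benzyloxy)-4-methylphenyl]methanol
Conditions: LiAlH4, THF, 0 °C to rt
Reagents that add atoms: none
Why: Hydride reduction of an aryl ester to the benzylic alcohol; aryl benzyl ethers are inert to LiAlH4.

Step 3
Reactants: 3 [3,5-bis(benzyloxy)-4-methylphenyl]methanol
Product: 4 {[3,5-bis(benzyloxy)-4-methylphenyl]methyl}triphenylphosphonium bromide
Conditions: PPh3·HBr, MeCN, reflux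
Reagents that add atoms: triphenylphosphine hydrobromide, Br.c1ccc(cc1)P(c1ccccc1)c1ccccc1
Why: Direct conversion of a benzylic alcohol into its phosphonium salt (benzylic bromide formed in situ, then SN2 by PPh3), a standard preparation for alkoxy-substituted benzyl alcohols; the salt should crystallise.

Step 4
Reactants: 5 erucic acid, (13Z)-docos-13-enoic acid
Product: 7 (13Z)-N-methoxy-N-methyldocos-13-enamide, via acyl imidazole 6 (not isolated)
Conditions: CDI, CH2Cl2, rt; then MeNH(OMe)·HCl, rt
Reagents that add atoms: N,O-dimethylhydroxylamine hydrochloride, Cl.CNOC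
Why: Weinreb amide formation by carbonyldiimidazole activation; the isolated Z alkene is untouched.

Step 5
Reactants: 7 (13Z)-N-methoxy-N-methyldocos-13-enamide
Product: 9 N-methoxy-N-methyl-13-oxotridecanamide, via ozonide 8 (not isolated)
Conditions: O3, CH2Cl2, −78 °C; then PPh3, −78 °C to rt
Reagents that add atoms: ozone, [O-][O+]=O
Why: Ozonolysis with reductive work-up (Criegee mechanism) cleaves the C13=C14 bond; the amide is inert and the nine-carbon co-product is removed by chromatography.

Step 6
Reactants: 4 {[3,5-bis(benzyloxy)-4-methylphenyl]methyl}triphenylphosphonium bromide; 9 N-methoxy-N-methyl-13-oxotridecanamide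
Product: 11 14-[3,5-bis(benzyloxy)-4-methylphenyl]-N-methoxy-N-methyltetradec-13-enamide (E/Z mixture), via phosphorus ylide 10 (not isolated)
Conditions: NaN(SiMe3)2, THF, 0 °C; then 9, −78 °C to rt
Reagents that add atoms: none
Why: Wittig olefination with a semi-stabilised benzylic ylide, which reacts with the aldehyde and not with the Weinreb amide at low temperature; the alkene geometry does not matter.

Step 7
Reactants: 11 14-[3,5-bis(benzyloxy)-4-methylphenyl]-N-methoxy-N-methyltetradec-13-enamide
Product: 12 14-[3,5-bis(benzyloxy)-4-methylphenyl]-N-methoxy-N-methyltetradecanamide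
Conditions: H2 (1 atm), 5% Pd/C, pyridine (0.5 equiv), EtOAc, rt
Reagents that add atoms: none
Why: Amine-poisoned Pd/C hydrogenation: pyridine suppresses hydrogenolysis of phenolic benzyl ethers while the disubstituted styrene is saturated; the amide N–O bond is stable under these conditions.

Step 8
Reactants: 13 methyl 3-oxopentanoate
Product: 15 methyl 4-methyl-3,5-dioxohexanoate (racemic), via dilithium dianion 14 (not isolated)
Conditions: LiN(iPr)2 (2.2 equiv), THF, −78 to 0 °C; then MeC(O)N(OMe)Me, −78 to 0 °C; aq. HCl
Reagents that add atoms: N-methoxy-N-methylacetamide, CC(=O)N(C)OC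
Why: γ-Acylation of a β-keto ester dianion (Huckin–Weiler dianion) with a Weinreb amide; the more basic C4 carbanion attacks and the chelated adduct prevents double addition. The new C4 centre is enolisable and is erased in step 10.

Step 9
Reactants: 15 methyl 4-methyl-3,5-dioxohexanoate; 12 14-[3,5-bis(benzyloxy)-4-methylphenyl]-N-methoxy-N-methyltetradecanamide
Product: 17 methyl 20-[3,5-bis(benzyloxy)-4-methylphenyl]-4-methyl-3,5,7-trioxoicosanoate (racemic), via trilithium trianion 16 (not isolated)
Conditions: LiN(iPr)2 (3.3 equiv), THF, −78 to 0 °C; then 12, −78 to 0 °C; cold dilute HCl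
Reagents that add atoms: none
Why: Harris-type polyanion acylation: the 2,4,6-trianion reacts at its last-formed and most nucleophilic carbon C6. The Weinreb chelate holds the adduct until the quench, so the product does not consume trianion; a cold acidic quench avoids premature cyclisation.

Step 10
Reactants: 17 methyl 20-[3,5-bis(benzyloxy)-4-methylphenyl]-4-methyl-3,5,7-trioxoicosanoate
Product: 19 methyl 6-{13-[3,5-bis(benzyloxy)-4-methylphenyl]tridecyl}-2,4-dihydroxy-3-methylbenzoate, via aldol carbinol 18 (not isolated)
Conditions: KOH (0.5 M), H2O/MeOH/THF, 0 °C to rt; then 1 M HCl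
Reagents that add atoms: none
Why: Biomimetic intramolecular aldol condensation with aromatisation, the reaction type established for 3,5,7-triketo esters as the laboratory copy of polyketide folding. In dilute hydroxide 17 is present as its enolates; the β-keto ester carbon C2 adds to the C7 ketone to give carbinol 18, which loses water by E1cB elimination and tautomerises at the C3 and C5 carbonyls to the benzene ring, completed on acidification. The closure is 6-exo-trig at the C7 carbonyl (6-(enolendo)-exo-trig in Baldwin's enolate terms) and forms ring A bond C5–C6. No stereocentre survives: the C4 centre of 17 and those of 18 are erased by aromatisation. Selectivity over Claisen closure of C6 onto the ester rests on the medium, since in water the ketone is the better electrophile and only the aldol path ends in irreversible aromatisation. Selectivity over aldol from the tether methylene C8 onto C3 rests on acidity, because C2 is doubly activated and C8 is an ordinary ketone α-carbon. The C4 methyl travels in the chain, so the arene needs no C-methylation, and the benzyl ethers and saturated tether are inert.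

Step 11
Reactants: 19 methyl 6-{13-[3,5-bis(benzyloxy)-4-methylphenyl]tridecyl}-2,4-dihydroxy-3-methylbenzoate
Product: 20 methyl 6-{13-[3,5-bis(benzyloxy)-4-methylphenyl]tridecyl}-2-hydroxy-4-methoxy-3-methylbenzoate
Conditions: MeI (1.2 equiv), K2CO3, acetone, rt
Reagents that add atoms: iodomethane, CI
Why: Chemoselective Williamson methylation: the hydroxyl ortho to the ester is held in a hydrogen bond to the carbonyl, so only the para hydroxyl (the future C2 oxygen) is alkylated, as in the known mono-methylation of orsellinate esters.

Step 12
Reactants: 20 methyl 6-{13-[3,5-bis(benzyloxy)-4-methylphenyl]tridecyl}-2-hydroxy-4-methoxy-3-methylbenzoate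
Product: 22 5-{13-[3,5-bis(benzyloxy)-4-methylphenyl]tridecyl}-3-methoxy-2-methylphenol, via carboxylic acid 21 (not isolated)
Conditions: KOH, DMSO/H2O, 110 °C; then HCl to pH 1, 90 °C
Reagents that add atoms: none
Why: Saponification of the hindered salicylate followed by acid-promoted protodecarboxylation; the ortho hydroxyl and para methoxy make the ipso carbon basic, as in orsellinic-type acids. Benzyl ethers tolerate both media.

Step 13
Reactants: 22 5-{13-[3,5-bis(benzyloxy)-4-methylphenyl]tridecyl}-3-methoxy-2-methylphenol
Product: 23 5-[13-(3-hydroxy-5-methoxy-4-methylphenyl)tridecyl]-2-methylbenzene-1,3-diol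
Conditions: H2 (1 atm), 10% Pd/C, EtOAc/MeOH, rt
Reagents that add atoms: none
Why: Hydrogenolysis of the two aryl benzyl ethers; nothing else in 22 is reducible under these conditions.

Step 14
Reactants: 23 5-[13-(3-hydroxy-5-methoxy-4-methylphenyl)tridecyl]-2-methylbenzene-1,3-diol
Product: 24 2-hydroxy-6-[13-(5-methoxy-4-methyl-3,6-dioxocyclohexa-1,4-dien-1-yl)tridecyl]-3-methylcyclohexa-2,5-diene-1,4-dione
Conditions: (KSO3)2NO (5 equiv), KH2PO4, H2O/acetone, rt
Reagents that add atoms: potassium nitrosodisulfonate (Fremy's salt), [K+].[K+].[O]N(S(=O)(=O)[O-])S(=O)(=O)[O-]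
Why: Teuber oxidation: one nitroxide radical abstracts the phenolic hydrogen, a second couples at the free para carbon and loss of imidodisulfonate gives the para-quinone. In ring A the para carbon is C1; in ring B the two hydroxyls have equivalent free para carbons (B1), and the second hydroxyl remains as the hydroxyquinone.

Step 15
Reactants: 24 2-hydroxy-6-[13-(5-methoxy-4-methyl-3,6-dioxocyclohexa-1,4-dien-1-yl)tridecyl]-3-methylcyclohexa-2,5-diene-1,4-dione
Product: 26 3-{13-[2,3,6-tris(acetyloxy)-5-methoxy-4-methylphenyl]tridecyl}-6-methylbenzene-1,2,4,5-tetrayl tetraacetate, via acetoxy bis-quinone 25 (not isolated)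
Conditions: Ac2O, H2SO4 (cat.), 0 °C to rt
Reagents that add atoms: acetic anhydride, CC(=O)OC(C)=O
Why: Thiele–Winter acetoxylation: the ring B hydroxyl is acetylated first, then each acid-activated quinone takes up acetate at its only unsubstituted carbon (C5, B5), enolises and is peracetylated. Both product arenes are hexasubstituted and cannot react further; the reaction type is known for trisubstituted methoxy- and hydroxyquinones.

Step 16
Reactants: 26 3-{13-[2,3,6-tris(acetyloxy)-5-methoxy-4-methylphenyl]tridecyl}-6-methylbenzene-1,2,4,5-tetrayl tetraacetate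
Product: 28 2,5-dihydroxy-3-[13-(2-hydroxy-5-methoxy-4-methyl-3,6-dioxocyclohexa-1,4-dien-1-yl)tridecyl]-6-methylcyclohexa-2,5-diene-1,4-dione, via hexahydroxy arene 27 (not isolated)
Conditions: K2CO3, MeOH, Ar, rt; then air; 1 M HCl
Reagents that add atoms: none
Why: Base-catalysed methanolysis of the seven aryl acetates under argon, then autoxidation of the electron-rich hydroxyhydroquinone anions on admission of air. In methanolic carbonate any exchange at the ring A methoxy is degenerate, and the hydroxyquinone anions resist further attack.

## Compound list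

1 | 3,5-dihydroxy-4-methylbenzoic acid | Cc1c(O)cc(C(=O)O)cc1O | starting material
2 | benzyl 3,5-bis(benzyloxy)-4-methylbenzoate | Cc1c(OCc2ccccc2)cc(C(=O)OCc2ccccc2)cc1OCc1ccccc1 | intermediate
3 | [3,5-bis(benzyloxy)-4-methylphenyl]methanol | Cc1c(OCc2ccccc2)cc(CO)cc1OCc1ccccc1 | intermediate
4 | {[3,5-bis(benzyloxy)-4-methylphenyl]methyl}triphenylphosphonium bromide | Cc1c(OCc2ccccc2)cc(C[P+](c2ccccc2)(c2ccccc2)c2ccccc2)cc1OCc1ccccc1.[Br-] | intermediate
5 | erucic acid, (13Z)-docos-13-enoic acid | CCCCCCCC/C=C\CCCCCCCCCCCC(=O)O | starting material
6 | (13Z)-1-(1H-imidazol-1-yl)docos-13-en-1-one | CCCCCCCC/C=C\CCCCCCCCCCCC(=O)n1ccnc1 | intermediate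
7 | (13Z)-N-methoxy-N-methyldocos-13-enamide | CCCCCCCC/C=C\CCCCCCCCCCCC(=O)N(C)OC | intermediate
8 | N-methoxy-N-methyl-12-(5-octyl-1,2,4-trioxolan-3-yl)dodecanamide (mixture of stereoisomers) | CCCCCCCCC1OOC(CCCCCCCCCCCC(=O)N(C)OC)O1 | intermediate
9 | N-methoxy-N-methyl-13-oxotridecanamide | O=CCCCCCCCCCCCC(=O)N(C)OC | intermediate
10 | {[3,5-bis(benzyloxy)-4-methylphenyl]methylidene}triphenylphosphorane | Cc1c(OCc2ccccc2)cc(C=P(c2ccccc2)(c2ccccc2)c2ccccc2)cc1OCc1ccccc1 | intermediate
11 | 14-[3,5-bis(benzyloxy)-4-methylphenyl]-N-methoxy-N-methyltetradec-13-enamide (E/Z mixture) | Cc1c(OCc2ccccc2)cc(C=CCCCCCCCCCCCC(=O)N(C)OC)cc1OCc1ccccc1 | intermediate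
12 | 14-[3,5-bis(benzyloxy)-4-methylphenyl]-N-methoxy-N-methyltetradecanamide | Cc1c(OCc2ccccc2)cc(CCCCCCCCCCCCCC(=O)N(C)OC)cc1OCc1ccccc1 | intermediate
13 | methyl 3-oxopentanoate | CCC(=O)CC(=O)OC | starting material
14 | dilithium dianion of methyl 3-oxopentanoate (carbanion sites C2 and C4) | [Li+].[Li+].C[CH-]C(=O)[CH-]C(=O)OC | intermediate
15 | methyl 4-methyl-3,5-dioxohexanoate (racemic) | COC(=O)CC(=O)C(C)C(C)=O | intermediate
16 | trilithium trianion of methyl 4-methyl-3,5-dioxohexanoate (carbanion sites C2, C4 and C6) | [Li+].[Li+].[Li+].COC(=O)[CH-]C(=O)[C-](C)C(=O)[CH2-] | intermediate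
17 | methyl 20-[3,5-bis(benzyloxy)-4-methylphenyl]-4-methyl-3,5,7-trioxoicosanoate (racemic, enolisable at C4) | COC(=O)CC(=O)C(C)C(=O)CC(=O)CCCCCCCCCCCCCc1cc(OCc2ccccc2)c(C)c(OCc2ccccc2)c1 | intermediate
18 | methyl 2-{13-[3,5-bis(benzyloxy)-4-methylphenyl]tridecyl}-2-hydroxy-5-methyl-4,6-dioxocyclohexane-1-carboxylate (mixture of stereoisomers and tautomers) | COC(=O)C1C(=O)C(C)C(=O)CC1(O)CCCCCCCCCCCCCc1cc(OCc2ccccc2)c(C)c(OCc2ccccc2)c1 | intermediate
19 | methyl 6-{13-[3,5-bis(benzyloxy)-4-methylphenyl]tridecyl}-2,4-dihydroxy-3-methylbenzoate | COC(=O)c1c(O)c(C)c(O)cc1CCCCCCCCCCCCCc1cc(OCc2ccccc2)c(C)c(OCc2ccccc2)c1 | intermediate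
20 | methyl 6-{13-[3,5-bis(benzyloxy)-4-methylphenyl]tridecyl}-2-hydroxy-4-methoxy-3-methylbenzoate | COC(=O)c1c(O)c(C)c(OC)cc1CCCCCCCCCCCCCc1cc(OCc2ccccc2)c(C)c(OCc2ccccc2)c1 | intermediate
21 | 6-{13-[3,5-bis(benzyloxy)-4-methylphenyl]tridecyl}-2-hydroxy-4-methoxy-3-methylbenzoic acid | OC(=O)c1c(O)c(C)c(OC)cc1CCCCCCCCCCCCCc1cc(OCc2ccccc2)c(C)c(OCc2ccccc2)c1 | intermediate
22 | 5-{13-[3,5-bis(benzyloxy)-4-methylphenyl]tridecyl}-3-methoxy-2-methylphenol | COc1cc(CCCCCCCCCCCCCc2cc(OCc3ccccc3)c(C)c(OCc3ccccc3)c2)cc(O)c1C | intermediate
23 | 5-[13-(3-hydroxy-5-methoxy-4-methylphenyl)tridecyl]-2-methylbenzene-1,3-diol | COc1cc(CCCCCCCCCCCCCc2cc(O)c(C)c(O)c2)cc(O)c1C | intermediate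
24 | 2-hydroxy-6-[13-(5-methoxy-4-methyl-3,6-dioxocyclohexa-1,4-dien-1-yl)tridecyl]-3-methylcyclohexa-2,5-diene-1,4-dione | COC1=C(C)C(=O)C=C(CCCCCCCCCCCCCC2=CC(=O)C(C)=C(O)C2=O)C1=O | intermediate
25 | 5-[13-(5-methoxy-4-methyl-3,6-dioxocyclohexa-1,4-dien-1-yl)tridecyl]-2-methyl-3,6-dioxocyclohexa-1,4-dien-1-yl acetate | COC1=C(C)C(=O)C=C(CCCCCCCCCCCCCC2=CC(=O)C(C)=C(OC(C)=O)C2=O)C1=O | intermediate
26 | 3-{13-[2,3,6-tris(acetyloxy)-5-methoxy-4-methylphenyl]tridecyl}-6-methylbenzene-1,2,4,5-tetrayl tetraacetate | COc1c(C)c(OC(C)=O)c(OC(C)=O)c(CCCCCCCCCCCCCc2c(OC(C)=O)c(OC(C)=O)c(C)c(OC(C)=O)c2OC(C)=O)c1OC(C)=O | intermediate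
27 | 3-[13-(2,3,6-trihydroxy-5-methoxy-4-methylphenyl)tridecyl]-6-methylbenzene-1,2,4,5-tetrol | COc1c(C)c(O)c(O)c(CCCCCCCCCCCCCc2c(O)c(O)c(C)c(O)c2O)c1O | intermediate
28 | 2,5-dihydroxy-3-[13-(2-hydroxy-5-methoxy-4-methyl-3,6-dioxocyclohexa-1,4-dien-1-yl)tridecyl]-6-methylcyclohexa-2,5-diene-1,4-dione | COC1=C(C)C(=O)C(O)=C(CCCCCCCCCCCCCC2=C(O)C(=O)C(C)=C(O)C2=O)C1=O | target

## Step count and risks

Total step count: 16. Longest linear sequence: 13 steps (steps 1, 2, 3, 6, 7 and 9 to 16).

**Step 10 (key step).** The 2-methyl-1,3-diketone unit may undergo hydroxide-induced retro-Claisen cleavage faster than it cyclises, because the methyl group lowers its enol content. Lactonisation to a 4-hydroxy-2-pyranone or Claisen closure could also compete, and poor solubility of the lipophilic substrate in aqueous base would slow the wanted path. Fallback (from 12, back at 19): ring A is built by Michael–Claisen annulation instead of polyketide folding. Reduction of 12 with LiAlH4 at −78 °C should give 14-[3,5-bis(benzyloxy)-4-methylphenyl]tetradecanal F1. Wittig reaction with the stabilised ylide 1-(triphenylphosphoranylidene)butan-2-one should give (4E)-18-[3,5-bis(benzyloxy)-4-methylphenyl]octadec-4-en-3-one F2. Conjugate addition of dimethyl malonate (NaOMe, MeOH, reflux) and Claisen closure from the ethyl-ketone methylene should give methyl 6-{13-[3,5-bis(benzyloxy)-4-methylphenyl]tridecyl}-2-hydroxy-3-methyl-4-oxocyclohex-2-ene-1-carboxylate F3. Dehydrogenation (DDQ, dioxane, heat) then leads to 19.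

**Step 9.** Formation of the trianion may be incomplete, proton transfer from the α-methylene of the amide may quench the terminal carbanion, the poorly soluble long-chain amide may acylate slowly at low temperature, and the product may cyclise during work-up. Fallback (from 12, back at 17): the tether is attached at the dianion stage and the ester carbon is added last. The dianion of 3-methylpentane-2,4-dione (2 equiv LiN(iPr)2) is acylated at its terminal carbon with 12 to give 19-[3,5-bis(benzyloxy)-4-methylphenyl]-3-methylnonadecane-2,4,6-trione F4. Its trianion is carboxylated with CO2 at the terminal methyl to give 20-[3,5-bis(benzyloxy)-4-methylphenyl]-4-methyl-3,5,7-trioxoicosanoic acid F5, which is esterified at once with diazomethane to 17.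

**Step 14.** The resorcinol ring B may be over-oxidised or undergo oxidative coupling, oxidation of the lipophilic triphenol may stall in the aqueous medium, and some ortho attack may occur on ring A. Fallback (from 23, back at 26): the oxidant is changed from a para-selective radical to the ortho-selective 2-iodoxybenzoic acid (DMF, rt). This should give 2-hydroxy-6-[13-(3-methoxy-4-methyl-5,6-dioxocyclohexa-1,3-dien-1-yl)tridecyl]-3-methylcyclohexa-2,5-diene-1,4-dione F6, with ring A as an ortho-quinone and ring B as the same hydroxyquinone as in 24 by tautomerism. Under the conditions of step 15 acetate adds to the last ring CH of each ring, so that F6 converges on 26.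

**Step 15.** Conjugate addition of acetate to the donor-substituted, trisubstituted ring A quinone may be slow, and the strong acid may exchange the vinylogous methyl ester for acetate and so erase the differentiation. Fallback (from 23, back at 27): the oxygens are introduced at the arene stage through formyl groups. Fourfold Rieche formylation (Cl2CHOMe, TiCl4) at the four free ring carbons gives 2-[13-(2,6-diformyl-3-hydroxy-5-methoxy-4-methylphenyl)tridecyl]-4,6-dihydroxy-5-methylbenzene-1,3-dicarbaldehyde F7. Fourfold Dakin oxidation (H2O2, aqueous base, Ar) converts each formyl group, which stands ortho or para to a hydroxyl, into a hydroxyl and gives 27, which is air-oxidised to 28 as in step 16.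

## Further compounds

F1 | step 10 | 14-[3,5-bis(benzyloxy)-4-methylphenyl]tetradecanal | Cc1c(OCc2ccccc2)cc(CCCCCCCCCCCCCC=O)cc1OCc1ccccc1
F2 | step 10 | (4E)-18-[3,5-bis(benzyloxy)-4-methylphenyl]octadec-4-en-3-one | CCC(=O)/C=C/CCCCCCCCCCCCCc1cc(OCc2ccccc2)c(C)c(OCc2ccccc2)c1
F3 | step 10 | methyl 6-{13-[3,5-bis(benzyloxy)-4-methylphenyl]tridecyl}-2-hydroxy-3-methyl-4-oxocyclohex-2-ene-1-carboxylate (racemic, mixture of diastereomers) | COC(=O)C1C(O)=C(C)C(=O)CC1CCCCCCCCCCCCCc1cc(OCc2ccccc2)c(C)c(OCc2ccccc2)c1
F4 | step 9 | 19-[3,5-bis(benzyloxy)-4-methylphenyl]-3-methylnonadecane-2,4,6-trione (racemic) | CC(=O)C(C)C(=O)CC(=O)CCCCCCCCCCCCCc1cc(OCc2ccccc2)c(C)c(OCc2ccccc2)c1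
F5 | step 9 | 20-[3,5-bis(benzyloxy)-4-methylphenyl]-4-methyl-3,5,7-trioxoicosanoic acid (racemic) | OC(=O)CC(=O)C(C)C(=O)CC(=O)CCCCCCCCCCCCCc1cc(OCc2ccccc2)c(C)c(OCc2ccccc2)c1
F6 | step 14 | 2-hydroxy-6-[13-(3-methoxy-4-methyl-5,6-dioxocyclohexa-1,3-dien-1-yl)tridecyl]-3-methylcyclohexa-2,5-diene-1,4-dione | COC1=C(C)C(=O)C(=O)C(CCCCCCCCCCCCCC2=CC(=O)C(C)=C(O)C2=O)=C1
F7 | step 15 | 2-[13-(2,6-diformyl-3-hydroxy-5-methoxy-4-methylphenyl)tridecyl]-4,6-dihydroxy-5-methylbenzene-1,3-dicarbaldehyde | COc1c(C)c(O)c(C=O)c(CCCCCCCCCCCCCc2c(C=O)c(O)c(C)c(O)c2C=O)c1C=O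
A1 | alternative 1 | 2-{6-[3-(benzyloxy)-5-methoxy-4-methylphenyl]hexyl}-2-{6-[3,5-bis(benzyloxy)-4-methylphenyl]hexyl}-1,3-dithiane | COc1cc(CCCCCCC2(CCCCCCc3cc(OCc4ccccc4)c(C)c(OCc4ccccc4)c3)SCCCS2)cc(OCc2ccccc2)c1C
A2 | alternative 1 | 1-(benzyloxy)-5-(6-bromohexyl)-3-methoxy-2-methylbenzene | COc1cc(CCCCCCBr)cc(OCc2ccccc2)c1C
A3 | alternative 1 | 1,3-bis(benzyloxy)-5-(6-bromohexyl)-2-methylbenzene | Cc1c(OCc2ccccc2)cc(CCCCCCBr)cc1OCc1ccccc1
A4 | alternative 1 | 1,3-dithiane | C1CSCSC1
A5 | alternative 2 | 2-{13-[3,5-bis(benzyloxy)-4-methylphenyl]tridecyl}-3-tert-butoxy-6-methoxy-5-methylbenzene-1,4-diol | COc1c(C)c(O)c(OC(C)(C)C)c(CCCCCCCCCCCCCc2cc(OCc3ccccc3)c(C)c(OCc3ccccc3)c2)c1O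
A6 | alternative 2 | 2-{13-[3,5-bis(benzyloxy)-4-methylphenyl]tridecyl}-3-tert-butoxy-4-hydroxy-4-(1-methoxyprop-1-en-2-yl)cyclobut-2-en-1-one (racemic, alkene geometry not defined) | COC=C(C)C1(O)C(OC(C)(C)C)=C(CCCCCCCCCCCCCc2cc(OCc3ccccc3)c(C)c(OCc3ccccc3)c2)C1=O
A7 | alternative 3 | 5-{13-[3-(benzyloxy)-5-methoxy-4-methylphenyl]tridecyl}-2-methyl-3-(triisopropylsilyloxy)phenol | COc1cc(CCCCCCCCCCCCCc2cc(O)c(C)c(O[Si](C(C)C)(C(C)C)C(C)C)c2)cc(OCc2ccccc2)c1C
A8 | alternative 3 | 3-{13-[3-(benzyloxy)-5-methoxy-4-methylphenyl]tridecyl}cyclobut-2-en-1-one | COc1cc(CCCCCCCCCCCCCC2=CC(=O)C2)cc(OCc2ccccc2)c1C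
A9 | alternative 3 | triisopropyl(prop-1-yn-1-yloxy)silane | CC#CO[Si](C(C)C)(C(C)C)C(C)C
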